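**Plan**

- Ring letters: upper unit A (phloroglucinol), C (pyran), B (pyrogallol); lower unit D, F, E with primed atoms; galloyl ring G. The retrosynthesis removes 13 benzyl ethers, then cuts the C4–C8′ interflavan bond and the O1′–C2′ bond of ring F in one retro-step. This gives a C4-activated, galloylated upper unit 12 and the open-chain cis-epoxyphenol 8.
- Enabling feature: C2′ is benzylic to ring E and vicinal to the C3′ carbinol, and O1′ is a phenol oxygen of ring D ortho to C4′H2. The O1′–C2′–C3′(OH) unit is therefore the opened form of a 2-(oxiranylmethyl)phenol; epoxide strain drives the closure, and the same free phenol makes ring D the C8′ nucleophile.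
- Epoxide 8 is used twice: closed alone it gives ring C of the upper unit (then C4–H oxidation and galloylation give 12), and as such it is the lower-unit partner. 8 comes from aldehyde 1 and phenol 3 by Friedel–Crafts allylation (C4′–C4a′ bond), E→Z switch and asymmetric epoxidation.
- Forward order: chain joined (steps 1–2), alkene geometry and epoxide (3–6), ring C (7), C4 activation and ester (8–9), C4–C8′ bond plus ring F in one operation (10), debenzylation (11).
- Stereochemistry: the single catalyst-controlled epoxidation (step 5) sets C3 of both units and, by inversion on ring closure, C2 of both. C4 is set by attack anti to the C2 and C3 substituents.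

Key step: step 10

Assumption: 1, 3 and 11 are taken as purchasable, and the sense of induction in step 5 is assigned by analogy with cis-β-methylstyrene and indene; the enantiomeric catalyst is equally available should the sense prove opposite.

**Step 1**
Reactants: 1 3,4,5-tris(benzyloxy)benzaldehyde
Product: 2 rac-1-[3,4,5-tris(benzyloxy)phenyl]prop-2-en-1-ol
Conditions: vinylmagnesium bromide (1.2 equiv), THF, −78 → 0 °C; sat. aq. NH4Cl
Reagents that add atoms: vinylmagnesium bromide, C=C[Mg]Br
Why: Grignard 1,2-addition to the aromatic aldehyde should give the racemic 1-arylallyl alcohol, whose stereocentre is erased in step 2.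

**Step 2**
Reactants: 2 rac-1-[3,4,5-tris(benzyloxy)phenyl]prop-2-en-1-ol; 3 3,5-bis(benzyloxy)phenol
Product: 4 3,5-bis(benzyloxy)-2-[(2E)-3-[3,4,5-tris(benzyloxy)phenyl]prop-2-en-1-yl]phenol
Conditions: H2SO4 on SiO2 (cat.), CH2Cl2, rt, 3 in two-fold excess
Reagents that add atoms: none
Why: Friedel–Crafts allylation, in which acid ionises 2 to the 1-arylallyl cation and ring D of 3 should capture its unsubstituted terminus through the carbon ortho to the free hydroxyl, giving the conjugated (E)-alkene as in the known acid-mediated cinnamylation of this phenol.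

**Step 3**
Reactants: 4 3,5-bis(benzyloxy)-2-[(2E)-3-[3,4,5-tris(benzyloxy)phenyl]prop-2-en-1-yl]phenol
Product: 5 tert-butyl{3,5-bis(benzyloxy)-2-[(2E)-3-[3,4,5-tris(benzyloxy)phenyl]prop-2-en-1-yl]phenoxy}dimethylsilane
Conditions: TBSCl, imidazole, DMF, rt
Reagents that add atoms: tert-butyldimethylsilyl chloride, CC(C)(C)[Si](C)(C)Cl
Why: Standard silylation masks the phenol, which would otherwise be oxidised in step 5 or add to the alkene or epoxide too early.

**Step 4**
Reactants: 5 tert-butyl{3,5-bis(benzyloxy)-2-[(2E)-3-[3,4,5-tris(benzyloxy)phenyl]prop-2-en-1-yl]phenoxy}dimethylsilane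
Product: 6 tert-butyl{3,5-bis(benzyloxy)-2-[(2Z)-3-[3,4,5-tris(benzyloxy)phenyl]prop-2-en-1-yl]phenoxy}dimethylsilane
Conditions: fac-Ir(ppy)3 [tris(2-phenylpyridinato)iridium] (1 mol%), blue LEDs (450 nm), degassed THF, rt; AgNO3–SiO2 chromatography
Reagents that add atoms: none
Why: Contra-thermodynamic E→Z photoisomerisation of a β-alkylstyrene by triplet energy transfer should work because the planar (E)-styrene is sensitised efficiently whereas the twisted (Z)-isomer is not, so the photostationary state should be Z-rich.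

**Step 5**
Reactants: 6 tert-butyl{3,5-bis(benzyloxy)-2-[(2Z)-3-[3,4,5-tris(benzyloxy)phenyl]prop-2-en-1-yl]phenoxy}dimethylsilane
Product: 7 tert-butyl{3,5-bis(benzyloxy)-2-{[(2R,3S)-3-[3,4,5-tris(benzyloxy)phenyl]oxiran-2-yl]methyl}phenoxy}dimethylsilane
Conditions: (S,S)-N,N′-bis(3,5-di-tert-butylsalicylidene)-1,2-cyclohexanediaminomanganese chloride (5 mol%), N-methylmorpholine N-oxide (5 equiv), mCPBA (2 equiv), CH2Cl2, −78 °C
Reagents that add atoms: mCPBA, OOC(=O)c1cccc(Cl)c1
Why: Jacobsen–Katsuki epoxidation of a cis-β-alkylstyrene, the favoured substrate class of this catalyst, should transfer oxygen to one enantioface and so set both epoxide stereocentres (expected 2R,3S with the S,S catalyst), while the low-temperature peracid protocol avoids hypochlorite, which would chlorinate ring D.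

**Step 6**
Reactants: 7 tert-butyl{3,5-bis(benzyloxy)-2-{[(2R,3S)-3-[3,4,5-tris(benzyloxy)phenyl]oxiran-2-yl]methyl}phenoxy}dimethylsilane
Product: 8 3,5-bis(benzyloxy)-2-{[(2R,3S)-3-[3,4,5-tris(benzyloxy)phenyl]oxiran-2-yl]methyl}phenol
Conditions: Bu4NF (1.1 equiv), AcOH (1.2 equiv), THF, −20 → 0 °C; used at once
Reagents that add atoms: none
Why: Buffered fluoride cleavage of the aryl silyl ether should free the phenol while acetic acid keeps it protonated, which suppresses base-induced 5-exo opening of the epoxide.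

**Step 7**
Reactants: 8 3,5-bis(benzyloxy)-2-{[(2R,3S)-3-[3,4,5-tris(benzyloxy)phenyl]oxiran-2-yl]methyl}phenol
Product: 9 (2R,3R)-5,7-bis(benzyloxy)-2-[3,4,5-tris(benzyloxy)phenyl]chroman-3-ol (penta-O-benzyl-epigallocatechin)
Conditions: (+)-camphor-10-sulfonic acid (10 mol%), CH2Cl2, −20 → 0 °C
Reagents that add atoms: none
Why: Acid-promoted intramolecular epoxide opening by the phenol (6-endo-tet at the benzylic carbon) should convert the cis-epoxide stereospecifically into the 2,3-cis flavan-3-ol, with C3 (R) carried over from the epoxide and C2 (R) arising by inversion of the (S)-benzylic carbon.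

**Step 8**
Reactants: 9 (2R,3R)-5,7-bis(benzyloxy)-2-[3,4,5-tris(benzyloxy)phenyl]chroman-3-ol
Product: 10 (2R,3R,4S)-5,7-bis(benzyloxy)-4-(2-ethoxyethoxy)-2-[3,4,5-tris(benzyloxy)phenyl]chroman-3-ol
Conditions: DDQ (2 equiv), 2-ethoxyethanol (5 equiv), CH2Cl2, rt
Reagents that add atoms: 2-ethoxyethanol, CCOCCO
Why: DDQ-mediated benzylic C–H oxidative etherification, well established for benzylated flavan-3-ols, should abstract hydride from the doubly oxygen-activated C4–H and let the alcohol add anti to the C2 aryl and C3 hydroxyl groups, setting the 4β (4S) ether.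

**Step 9**
Reactants: 10 (2R,3R,4S)-5,7-bis(benzyloxy)-4-(2-ethoxyethoxy)-2-[3,4,5-tris(benzyloxy)phenyl]chroman-3-ol; 11 3,4,5-tris(benzyloxy)benzoic acid
Product: 12 (2R,3R,4S)-5,7-bis(benzyloxy)-4-(2-ethoxyethoxy)-2-[3,4,5-tris(benzyloxy)phenyl]chroman-3-yl 3,4,5-tris(benzyloxy)benzoate
Conditions: DCC (3 equiv), 4-(dimethylamino)pyridine (cat.), CH2Cl2, rt
Reagents that add atoms: none
Why: Steglich esterification of the secondary C3 hydroxyl should proceed without touching the acid-labile C4 ether and installs the only galloyl group before the second unit (with its own C3′ hydroxyl) is present.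

**Step 10**
Reactants: 12 (2R,3R,4S)-5,7-bis(benzyloxy)-4-(2-ethoxyethoxy)-2-[3,4,5-tris(benzyloxy)phenyl]chroman-3-yl 3,4,5-tris(benzyloxy)benzoate; 8 3,5-bis(benzyloxy)-2-{[(2R,3S)-3-[3,4,5-tris(benzyloxy)phenyl]oxiran-2-yl]methyl}phenol
Product: 14 trideca-O-benzyl epigallocatechin-3-O-gallate-(4β→8)-epigallocatechin, via seco-dimer epoxyphenol 13 (not isolated)
Conditions: 8 (1.5 equiv), Me3SiOTf (0.3 equiv), CH2Cl2, −78 °C, then −20 °C; Et3N quench
Reagents that add atoms: none
Why: Proposed new method: Me3SiOTf ionises the C4 ether of 12 to a benzylic cation stabilised by ring A and by the C3 galloyl carbonyl, ring D of 8 (the most electron-rich arene present because of its free phenol) attacks it through the carbon ortho to that hydroxyl to give 13, and the same acid then activates the cis-epoxide so that the neighbouring phenol oxygen opens it at the benzylic carbon, forming the O1′–C2′ bond and ring F. The closest known reaction types are the silyl-triflate-mediated C4→C8 Friedel–Crafts union of 4-alkoxyflavan-3-ol electrophiles with benzylated flavan-3-ols and the acid-promoted cyclisation of 2-(3-aryloxiranylmethyl)phenols to flavan-3-ols (step 7), whose merger on an uncyclised epoxyphenol has not been described. Ring F closes in the 6-endo-tet mode, favoured over 5-exo because positive charge develops at the carbon benzylic to ring E. C4 is set as 4β by attack anti to the C3 acyloxy and C2 aryl groups (with possible acyloxonium participation), C2′ is set as R by inversion at the (S)-epoxide carbon, and C3′ (R) is carried over from the epoxide, so the cis-epoxide becomes the 2,3-cis lower unit and releases the only free hydroxyl of 14. The step needs C-arylation ortho to the phenol (future C8′) and not at the carbon flanked by two benzyloxy groups (future C6′), which the steric bias known for 5,7-di-O-benzylflavans and ortho delivery through the phenol oxygen should secure, and it needs SN2-type opening without ionisation, which the low temperature and the only moderately donating tribenzyloxyphenyl group should secure. If the epoxide opens first, the sequence passes through 9 and the same C8 arylation, so both orders converge on 14.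

**Step 11**
Reactants: 14 trideca-O-benzyl epigallocatechin-3-O-gallate-(4β→8)-epigallocatechin
Product: 15 epigallocatechin-3-O-gallate-(4β→8)-epigallocatechin (target)
Conditions: H2 (1 atm), Pd(OH)2/C, THF/MeOH/H2O, rt; filtration, lyophilisation
Reagents that add atoms: none
Why: Hydrogenolysis of the thirteen benzyl ethers over Pd(OH)2/C, the standard last step for benzylated proanthocyanidin gallates, should leave the ester, the interflavan bond and all five stereocentres untouched.

**Compound list**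

1 | 3,4,5-tris(benzyloxy)benzaldehyde | O=Cc1cc(OCc2ccccc2)c(OCc2ccccc2)c(OCc2ccccc2)c1 | starting material
2 | rac-1-[3,4,5-tris(benzyloxy)phenyl]prop-2-en-1-ol | C=CC(O)c1cc(OCc2ccccc2)c(OCc2ccccc2)c(OCc2ccccc2)c1 | intermediate
3 | 3,5-bis(benzyloxy)phenol | Oc1cc(OCc2ccccc2)cc(OCc2ccccc2)c1 | starting material
4 | 3,5-bis(benzyloxy)-2-[(2E)-3-[3,4,5-tris(benzyloxy)phenyl]prop-2-en-1-yl]phenol | Oc1cc(OCc2ccccc2)cc(OCc2ccccc2)c1C/C=C/c1cc(OCc2ccccc2)c(OCc2ccccc2)c(OCc2ccccc2)c1 | intermediate
5 | tert-butyl{3,5-bis(benzyloxy)-2-[(2E)-3-[3,4,5-tris(benzyloxy)phenyl]prop-2-en-1-yl]phenoxy}dimethylsilane | CC(C)(C)[Si](C)(C)Oc1cc(OCc2ccccc2)cc(OCc2ccccc2)c1C/C=C/c1cc(OCc2ccccc2)c(OCc2ccccc2)c(OCc2ccccc2)c1 | intermediate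
6 | tert-butyl{3,5-bis(benzyloxy)-2-[(2Z)-3-[3,4,5-tris(benzyloxy)phenyl]prop-2-en-1-yl]phenoxy}dimethylsilane | CC(C)(C)[Si](C)(C)Oc1cc(OCc2ccccc2)cc(OCc2ccccc2)c1C/C=C\c1cc(OCc2ccccc2)c(OCc2ccccc2)c(OCc2ccccc2)c1 | intermediate
7 | tert-butyl{3,5-bis(benzyloxy)-2-{[(2R,3S)-3-[3,4,5-tris(benzyloxy)phenyl]oxiran-2-yl]methyl}phenoxy}dimethylsilane (cis-epoxide) | CC(C)(C)[Si](C)(C)Oc1cc(OCc2ccccc2)cc(OCc2ccccc2)c1C[C@H]1O[C@H]1c1cc(OCc2ccccc2)c(OCc2ccccc2)c(OCc2ccccc2)c1 | intermediate
8 | 3,5-bis(benzyloxy)-2-{[(2R,3S)-3-[3,4,5-tris(benzyloxy)phenyl]oxiran-2-yl]methyl}phenol (cis-epoxyphenol) | Oc1cc(OCc2ccccc2)cc(OCc2ccccc2)c1C[C@H]1O[C@H]1c1cc(OCc2ccccc2)c(OCc2ccccc2)c(OCc2ccccc2)c1 | intermediate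
9 | (2R,3R)-5,7-bis(benzyloxy)-2-[3,4,5-tris(benzyloxy)phenyl]chroman-3-ol (penta-O-benzyl-epigallocatechin) | O[C@@H]1Cc2c(OCc3ccccc3)cc(OCc3ccccc3)cc2O[C@@H]1c1cc(OCc2ccccc2)c(OCc2ccccc2)c(OCc2ccccc2)c1 | intermediate
10 | (2R,3R,4S)-5,7-bis(benzyloxy)-4-(2-ethoxyethoxy)-2-[3,4,5-tris(benzyloxy)phenyl]chroman-3-ol (4β ether) | O[C@@H]1[C@@H](OCCOCC)c2c(OCc3ccccc3)cc(OCc3ccccc3)cc2O[C@@H]1c1cc(OCc2ccccc2)c(OCc2ccccc2)c(OCc2ccccc2)c1 | intermediate
11 | 3,4,5-tris(benzyloxy)benzoic acid | OC(=O)c1cc(OCc2ccccc2)c(OCc2ccccc2)c(OCc2ccccc2)c1 | starting material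
12 | (2R,3R,4S)-5,7-bis(benzyloxy)-4-(2-ethoxyethoxy)-2-[3,4,5-tris(benzyloxy)phenyl]chroman-3-yl 3,4,5-tris(benzyloxy)benzoate | O=C(O[C@@H]1[C@@H](OCCOCC)c2c(OCc3ccccc3)cc(OCc3ccccc3)cc2O[C@@H]1c1cc(OCc2ccccc2)c(OCc2ccccc2)c(OCc2ccccc2)c1)c1cc(OCc2ccccc2)c(OCc2ccccc2)c(OCc2ccccc2)c1 | intermediate
13 | (2R,3R,4S)-5,7-bis(benzyloxy)-4-{4,6-bis(benzyloxy)-2-hydroxy-3-{[(2R,3S)-3-[3,4,5-tris(benzyloxy)phenyl]oxiran-2-yl]methyl}phenyl}-2-[3,4,5-tris(benzyloxy)phenyl]chroman-3-yl 3,4,5-tris(benzyloxy)benzoate (4β aryl; seco-dimer, the CIP label at C4 differs from 14 only because of the free phenol) | O=C(O[C@@H]1[C@@H](c2c(O)c(C[C@H]3O[C@H]3c3cc(OCc4ccccc4)c(OCc4ccccc4)c(OCc4ccccc4)c3)c(OCc3ccccc3)cc2OCc2ccccc2)c2c(OCc3ccccc3)cc(OCc3ccccc3)cc2O[C@@H]1c1cc(OCc2ccccc2)c(OCc2ccccc2)c(OCc2ccccc2)c1)c1cc(OCc2ccccc2)c(OCc2ccccc2)c(OCc2ccccc2)c1 | intermediate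
14 | (2R,3R,4R)-5,7-bis(benzyloxy)-4-{(2R,3R)-5,7-bis(benzyloxy)-3-hydroxy-2-[3,4,5-tris(benzyloxy)phenyl]chroman-8-yl}-2-[3,4,5-tris(benzyloxy)phenyl]chroman-3-yl 3,4,5-tris(benzyloxy)benzoate | O=C(O[C@@H]1[C@@H](c2c(OCc3ccccc3)cc(OCc3ccccc3)c3c2O[C@H](c2cc(OCc4ccccc4)c(OCc4ccccc4)c(OCc4ccccc4)c2)[C@H](O)C3)c2c(OCc3ccccc3)cc(OCc3ccccc3)cc2O[C@@H]1c1cc(OCc2ccccc2)c(OCc2ccccc2)c(OCc2ccccc2)c1)c1cc(OCc2ccccc2)c(OCc2ccccc2)c(OCc2ccccc2)c1 | intermediate
15 | (2R,3R,4R)-5,7-dihydroxy-4-[(2R,3R)-3,5,7-trihydroxy-2-(3,4,5-trihydroxyphenyl)chroman-8-yl]-2-(3,4,5-trihydroxyphenyl)chroman-3-yl 3,4,5-trihydroxybenzoate | O=C(O[C@@H]1[C@@H](c2c(O)cc(O)c3c2O[C@H](c2cc(O)c(O)c(O)c2)[C@H](O)C3)c2c(O)cc(O)cc2O[C@@H]1c1cc(O)c(O)c(O)c1)c1cc(O)c(O)c(O)c1 | target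

**Totals**

Total step count: 11. Longest linear sequence: 11 steps (1 → 2 → 4 → 5 → 6 → 7 → 8 → 9 → 10 → 12 → 14 → 15; epoxide 8 enters a second time in step 10).

**Steps most likely to fail**

1. Step 10 (Proposed new method). The epoxide may ionise or undergo a 1,2-shift before the phenol attacks, which would lose stereospecificity at C2′. Arylation may also occur at the hindered ring-D carbon, or 12 may self-condense. Fallback with known chemistry: the two events are separated. Isolated 9 from step 7 (about 3 equiv) is used as the nucleophile toward 12 with Me3SiOTf in CH2Cl2 at −78 °C, the established C4→C8 Friedel–Crafts union of benzylated flavan-3-ols. This fallback sets out from 9 and 12, comes back to the route at 14, and makes no compound outside the list (F0).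

2. Step 5. Bond rotation in the stepwise oxygen transfer may leak cis geometry into trans-epoxide, or facial discrimination on this hindered Z-alkene may be insufficient. Fallback (it sets out from 5 and therefore also covers an inseparable mixture from step 4): the E-alkene 5 is epoxidised by Shi epoxidation with the enantiomer of the fructose-derived ketone (1,2:4,5-di-O-isopropylidene-β-L-erythro-2,3-hexodiulo-2,6-pyranose), KHSO5 and K2CO3 buffer at 0 °C. This oxidation is concerted and reliable for trans-β-alkylstyrenes and should give tert-butyl{3,5-bis(benzyloxy)-2-{[(2S,3S)-3-[3,4,5-tris(benzyloxy)phenyl]oxiran-2-yl]methyl}phenoxy}dimethylsilane F1. Bu4NF/AcOH then frees the trans-epoxyphenol F2. Camphorsulfonic acid closes it (6-endo, inversion) to (2R,3S)-penta-O-benzyl-gallocatechin F3. Dess–Martin periodinane oxidises C3 to the (2R)-flavan-3-one F4. LiBH(s-Bu)3 in THF at −78 °C, delivering hydride anti to the C2 aryl group, should give 9, where the fallback comes back to the route. Steps 8 and 9 follow as written; since 8 is then not at hand, the union is run as in the fallback to step 10.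

3. Step 6. The liberated phenoxide may open the epoxide in the 5-exo sense, or the epoxyphenol may cyclise uncontrolled during unmasking or chromatography. Fallback: 7 is treated with HF·pyridine in THF at 0 °C. The acidic fluoride removes the silyl group and the freed phenol closes the ring in the 6-endo sense in the same flask, giving 9 directly. The fallback sets out from 7 and comes back to the route at 9; the union is then run as in the fallback to step 10, and no compound outside the list is made (F0).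

**Further compounds**

F0 | step 10 | none | none
F1 | step 5 | tert-butyl{3,5-bis(benzyloxy)-2-{[(2S,3S)-3-[3,4,5-tris(benzyloxy)phenyl]oxiran-2-yl]methyl}phenoxy}dimethylsilane | CC(C)(C)[Si](C)(C)Oc1cc(OCc2ccccc2)cc(OCc2ccccc2)c1C[C@@H]1O[C@H]1c1cc(OCc2ccccc2)c(OCc2ccccc2)c(OCc2ccccc2)c1
F2 | step 5 | 3,5-bis(benzyloxy)-2-{[(2S,3S)-3-[3,4,5-tris(benzyloxy)phenyl]oxiran-2-yl]methyl}phenol | Oc1cc(OCc2ccccc2)cc(OCc2ccccc2)c1C[C@@H]1O[C@H]1c1cc(OCc2ccccc2)c(OCc2ccccc2)c(OCc2ccccc2)c1
F3 | step 5 | (2R,3S)-5,7-bis(benzyloxy)-2-[3,4,5-tris(benzyloxy)phenyl]chroman-3-ol (penta-O-benzyl-gallocatechin) | O[C@H]1Cc2c(OCc3ccccc3)cc(OCc3ccccc3)cc2O[C@@H]1c1cc(OCc2ccccc2)c(OCc2ccccc2)c(OCc2ccccc2)c1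
F4 | step 5 | (2R)-5,7-bis(benzyloxy)-2-[3,4,5-tris(benzyloxy)phenyl]chroman-3-one | O=C1Cc2c(OCc3ccccc3)cc(OCc3ccccc3)cc2O[C@@H]1c1cc(OCc2ccccc2)c(OCc2ccccc2)c(OCc2ccccc2)c1
F0 | step 6 | none | none
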